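## Structural features

Target 33 joins two lignan-type units through one methylene carbon: a 2,3,4-trisubstituted tetrahydrofuran (O1, C2–C5) and a 2-aryl-3-hydroxymethyl-2,3-dihydrobenzofuran (O1', C2', C3', benzo ring B = C3a'–C7a'), with C7 linking C4 to C6' of ring B. The tetrahydrofuran carries ring A (3-hydroxy-4-methoxyphenyl) on C2, the hydroxymethyl carbon C9 on C3 and C7 on C4; its three contiguous stereocentres are 2R,3S,4S, so C9 and C7 are cis to each other and both trans to ring A. The dihydrobenzofuran carries ring C (4-hydroxy-3-methoxyphenyl) on C2' and the hydroxymethyl carbon C9' on C3' in a trans relationship (2'S,3'R). Ring B is a resorcinol with one oxygen methylated (C4'), the other in the furan ring (C7a'), and carbon substituents at C3a' and C6'. The two stereo-clusters are insulated from each other by C7 and ring B, so each must be set in the absolute sense on its own. The fragile points are the two benzylic C–O bonds (C2–O1 para to the ring A methoxy group, C2'–O1' para to the ring C oxygen): they ionise under acid, can be hydrogenolysed, and C2'–O1' can open through a quinone methide under base once the ring C phenol is free; the electron-rich arenes also limit oxidants. The real difficulty is the tetrahydrofuran triad, whose 3,4-cis arrangement is not thermodynamically favoured and must be made on a substrate that already holds the dihydrobenzofuran. The key step exploits the cis placement of C9 and C7 on the adjacent carbons C3 and C4, opposite to ring A: this is the imprint of a cis-fused 3-oxabicyclo[3.2.0]heptane with ring A exo in which C7 and C9 are bonded, so a [2+2] cycloaddition of a C4=C7 styrene (ring B) with a C3=C9 alkene, followed by scission of C7–C9 at the benzylic carbon, delivers the triad.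

## Logic of the disconnections

33 to 32: the three O–Si bonds are cut. Both phenols and C9'–OH are carried as silyl ethers so that the last step is one fluoride treatment, with no hydrogenolysis and no acid next to the two benzylic C–O bonds. The forward step must be buffered so that the ring C phenoxide does not open the dihydrobenzofuran.

32 to 30 (through 31): C7 and C9 are reconnected and C9 becomes a carbinol. The two cis side arms become a cyclobutane, which turns an acyclic stereochemical problem into a ring-fusion problem. The forward step needs an alkoxy radical at C9 that fragments towards benzylic C7, and 31 must be reduced before C3 epimerises.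

30 to 29: C9–O is exchanged for C9–B. Boron is a placeholder that makes the alkene partner easy to prepare. The forward oxidation must be stereoretentive in principle and mild enough for aryl silyl ethers.

29 to 28 (key): C3–C4 and C7–C9 are cut. Two rings and four stereocentres fall back to an acyclic bis-allylic ether with one stereocentre (C2). The forward step needs selective triplet excitation of the styrene and facial control from C2.

28 to 26 and 27: the C9–B and C3–H bonds are removed, leaving a terminal alkyne. The forward hydroboration must be syn, anti-Markovnikov and blind to the styrene.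

26 to 25 and 20: the C5–O1 ether bond is cut, which divides the molecule into the ring A carbinol and the dihydrobenzofuran allylic bromide. The forward O-alkylation does not touch the carbinol centre but must avoid excess base.

25 to 24, then to 22 and 23, then to 21: the C2–C3 bond is cut at the aldehyde. One catalytic asymmetric alkynylation sets C2; the forward steps need high enantioselectivity with an electron-rich aldehyde and a neutral removal of the alkynyl silyl group.

20 to 19, then to 17 and 18: the C6'–C7 bond is cut. The three-carbon arm arrives in one coupling with its E geometry, and the aryl bromide of 17 is an inert handle through all earlier steps. The coupling base must spare the aryl silyl ether.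

17 to 16, then to 14 (through 15): the O1'–C2' bond is cut. Ring closure by benzylic substitution makes C2' follow from C3' (trans), so only C3' needs absolute control. The forward step must trap the cation faster than it loses the C3' proton.

14 to 13, then to 10 and 12, then to 11: the C2'–C3' bond is cut as an auxiliary-controlled aldol, and reductive removal of the auxiliary delivers C9' at the alcohol level. The forward step needs a Z-enolate from a hindered arylacetyl imide and no retro-aldol.

10 to 7 and 8, and 7 to 6, then to 3 and 4: the N-acyl bond and then the C3'–C9' bond are cut, a one-carbon homologation of an aldehyde. The forward steps must tolerate the aryl bromide and the acetal.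

3 to 2 to 1: the acetal O–C bond and one O–CH3 bond are cut. The two equivalent methoxy groups of 1 are differentiated at the start by chelation; the forward demethylation must stop at one.

## Other disconnections considered

Alternative 1: The cut is C3a'–C3' of the dihydrobenzofuran, traced back to the bond between the carbonyl carbon and ring B of flavanone A1. In the forward step PhI(OAc)2 and H2SO4 in trimethyl orthoformate put trivalent iodine on C3 of the enol ether of A1; ring B migrates from the carbonyl carbon to that carbon as iodobenzene leaves, and the resulting cation is captured as the methyl ester, giving trans ester A2.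
- In its favour: A1 comes from simple aromatic ketone and aldehyde building blocks, so the two ring B oxygens are differentiated from the outset, C9' arrives at the ester level, and the trans relationship is the thermodynamic one for an enolisable ester. The tosylate should resist the oxidant.
- Against it here: A1 must be enantiopure, and flavanones can racemise by reversible ring opening under the acid that the contraction needs. The aryl chloride of A2 is a poorer coupling handle than the bromide of 17. Tosylate removal adds a basic or reductive step on a base-sensitive phenylcoumaran. The tetrahydrofuran triad is not addressed at all.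
- Comparison: structurally it only replaces the sequence to 17 and still needs the chosen key step or another solution for C2–C4. Mechanistically its control element is C2', which can be lost, whereas the chosen aldol fixes C3' with an auxiliary of predictable sense. On step economy for the dihydrobenzofuran alone the alternative is the better (roughly half the steps), and on trans selectivity the two are equal.

Alternative 2: The cut goes through ring B itself, along C7a'–C3a' and C4'–C5', and gives cyclobutenone A3 (carrying the complete tetrahydrofuran half) and siloxyalkyne A4 (carrying C2', C3' and ring C). In the forward step heating in toluene triggers two 4π-electrocyclic openings, a [2+2] addition and a 6π closure, and tautomerisation gives resorcinol mono-silyl ether A5.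
- In its favour: it is the most convergent plan, the substitution pattern of ring B is dictated by the pericyclic cascade, the two ring B oxygens are born differentiated (OH and OTIPS), and no metal is needed.
- Against it here: A3 must already contain the 2R,3S,4S triad, so the hardest problem is moved, not solved. A4 is a sensitive chiral ynol ether needing its own asymmetric synthesis. After the union there remain ring closure at C2' with inversion (on a p-alkoxybenzylic alcohol that tends to ionise), exchange of the silyl group for methyl, and hydrogenolysis of four benzyl ethers, two of them alkyl benzyl ethers, next to two benzylic C–O bonds.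
- Comparison: on convergence and on regiochemical control of ring B the alternative is equal or better (no demethylation, no homologation). Mechanistically both rely on well-behaved pericyclic or photochemical events. On total step count and on the safety of the end game the chosen plan should be better.

Alternative 3: The cut removes O1'–C7a' and C3a'–C3', so the dihydrofuran ring is annulated onto an aryne from silyl triflate A6 (carrying the tetrahydrofuran half) and erythro epoxy alcohol A7. In the forward step CsF releases the aryne from A6; the cesium alkoxide of A7 adds at the aryne carbon remote from the methoxy group, and the aryl anion next to the methoxy group opens the oxirane at C3' (5-exo-tet, inversion), giving A8 with the trans arrangement and a free C9' hydroxyl.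
- In its favour: both ring bonds, both stereocentres (from one enantiopure epoxy alcohol) and C9'–OH come in one step on the fully elaborated half; the methoxy group directs the regiochemistry; A8 is one deprotection from 33.
- Against it here: aryl anions formed by alkoxide addition to arynes are normally quenched by proton transfer faster than they attack an unactivated oxirane. The alkoxide of A7 can undergo Payne rearrangement. A6 needs an ortho-silyl phenol built late on a complex substrate. The triad must again come from elsewhere, and the final hydrogenolysis includes an alkyl benzyl ether.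
- Comparison: on paper this is the shortest and most convergent route to the dihydrobenzofuran, and on step economy it is the better. Mechanistically the tandem addition–oxirane opening has thin precedent, whereas every step of the chosen plan belongs to an established reaction type, so the chosen plan trades steps for certainty.

Key step: step 18

Remark on the chemistry: 1 is taken as a catalogue compound (otherwise one step from 1-bromo-3,5-dimethoxybenzene by lithiation between the methoxy groups and formylation).
Remark on the chemistry: the ligand antipode in step 14 is assumed from the facial model and would be checked on 24 by Mosher ester analysis.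
Remark on the chemistry: the phenols are carried as triisopropylsilyl ethers so that no hydrogenolysis is needed, and 29 is drawn as one C6/C7 epimer of a mixture that converges.
Abbreviations in names:
- ArA = 4-methoxy-3-(triisopropylsilyloxy)phenyl (ring A)
- ArC = 3-methoxy-4-(triisopropylsilyloxy)phenyl (ring C)
- ArB = 4-bromo-2-methoxy-6-(methoxymethoxy)phenyl
- DHB = (2S,3R)-3-[(tert-butyldimethylsilyloxy)methyl]-4-methoxy-2-ArC-2,3-dihydro-1-benzofuran-6-yl
- Bpin = 4,4,5,5-tetramethyl-1,3,2-dioxaborolan-2-yl

## Route

Step 1
Reactants: 1 4-bromo-2,6-dimethoxybenzaldehyde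
Product: 2 4-bromo-2-hydroxy-6-methoxybenzaldehyde
Conditions: BCl3 (1.1 equiv), CH2Cl2, −78 → 0 °C; then H2O
Reagents that add atoms: none
Why: Lewis-acid ether cleavage under chelation control: boron binds the aldehyde oxygen and removes one flanking methyl group through a six-membered chelate, and the aryloxyboron chelate deactivates the second, equivalent methoxy group, so the symmetric ring is desymmetrised without a regiochemical question.

Step 2
Reactants: 2 4-bromo-2-hydroxy-6-methoxybenzaldehyde
Product: 3 4-bromo-2-methoxy-6-(methoxymethoxy)benzaldehyde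
Conditions: MeOCH2Cl, iPr2NEt, CH2Cl2, 0 °C → rt
Reagents that add atoms: chloromethyl methyl ether, COCCl
Why: O-alkylation of the phenol with an α-chloro ether (acetal protection); the methoxymethyl ether should survive the basic and reductive steps 3 to 8 and leave under the acid of step 9.

Step 3
Reactants: 3 4-bromo-2-methoxy-6-(methoxymethoxy)benzaldehyde; 4 p-toluenesulfonylmethyl isocyanide
Product: 6 2-[4-bromo-2-methoxy-6-(methoxymethoxy)phenyl]acetonitrile, via vinylformamide adduct 5 (not isolated)
Conditions: KOtBu, DME, −35 °C → rt; then MeOH, reflux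
Reagents that add atoms: none
Why: Van Leusen reductive cyanation: the isocyanide anion adds to the aldehyde, the oxazoline opens to 5, and methanolysis with loss of methyl formate and sulfinate gives the homologous nitrile, which forms the C3'–C9' bond and tolerates the aryl bromide and the acetal.

Step 4
Reactants: 6 2-[4-bromo-2-methoxy-6-(methoxymethoxy)phenyl]acetonitrile
Product: 7 2-[4-bromo-2-methoxy-6-(methoxymethoxy)phenyl]acetic acid
Conditions: KOH, EtOH/H2O, reflux; then 1 M HCl to pH 4, 0 °C
Reagents that add atoms: potassium hydroxide, [K+].[OH-]; water, O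
Why: Base hydrolysis of an unhindered benzylic nitrile; cold acidification only to pH 4 should free the acid without cleaving the acetal.

Step 5
Reactants: 7 2-[4-bromo-2-methoxy-6-(methoxymethoxy)phenyl]acetic acid; 8 (S)-4-benzyl-1,3-oxazolidin-2-one
Product: 10 (S)-4-benzyl-3-(2-ArB-acetyl)-1,3-oxazolidin-2-one, via mixed pivalic anhydride 9 (not isolated)
Conditions: tBuCOCl, Et3N, THF, −20 °C; then 8, LiCl, −20 °C → rt
Reagents that add atoms: none
Why: N-acylation of the Evans oxazolidinone through the mixed anhydride with LiCl/Et3N, which avoids strong base on the acidic arylacetyl unit.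

Step 6
Reactants: 11 vanillin (4-hydroxy-3-methoxybenzaldehyde)
Product: 12 3-methoxy-4-(triisopropylsilyloxy)benzaldehyde
Conditions: iPr3SiCl, imidazole, DMF, rt
Reagents that add atoms: chlorotriisopropylsilane, CC(C)[Si](Cl)(C(C)C)C(C)C
Why: Silylation of a phenol; the aryl triisopropylsilyl ether should withstand Lewis acid, hydride, dilute acid and mild base and leaves with fluoride in step 21.

Step 7
Reactants: 10 (S)-4-benzyl-3-(2-ArB-acetyl)-1,3-oxazolidin-2-one; 12 3-methoxy-4-(triisopropylsilyloxy)benzaldehyde
Product: 13 (S)-4-benzyl-3-[(2S,3S)-2-ArB-3-hydroxy-3-ArC-propanoyl]-1,3-oxazolidin-2-one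
Conditions: Bu2BOTf, iPr2NEt, CH2Cl2, −78 → 0 °C; then 12, −78 → 0 °C; pH 7 buffer, MeOH, H2O2
Reagents that add atoms: none
Why: Evans syn-aldol: the Z-boron enolate reacts through a Zimmerman–Traxler chair on the enolate face opposite the benzyl group of the auxiliary, setting the α-centre (2S in 13, the future 3'R) and the carbinol (3S); only the α-centre is needed later.

Step 8
Reactants: 13 (S)-4-benzyl-3-[(2S,3S)-2-ArB-3-hydroxy-3-ArC-propanoyl]-1,3-oxazolidin-2-one
Product: 14 (1S,2R)-2-ArB-1-ArC-propane-1,3-diol
Conditions: LiBH4, THF, H2O (1 equiv), 0 °C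
Reagents that add atoms: none
Why: Reductive cleavage of the imide gives the primary alcohol (C9') and returns the auxiliary; after this step the α-aryl centre is no longer enolisable.

Step 9
Reactants: 14 (1S,2R)-2-ArB-1-ArC-propane-1,3-diol
Product: 16 [(2S,3R)-6-bromo-4-methoxy-2-ArC-2,3-dihydro-1-benzofuran-3-yl]methanol, via phenol triol 15 (not isolated)
Conditions: HCl (0.5 M in MeOH), THF, 0 °C → rt
Reagents that add atoms: none
Why: Acid-catalysed acetal exchange frees the ring B phenol (15), and ionisation of the p-silyloxybenzylic alcohol gives a cation that the neighbouring phenol traps in a 5-exo closure (SN1 cycloetherification). The trans ring is both the kinetic and the thermodynamic product, so C2' follows from C3' and ends as 2'S; intramolecular capture should outrun loss of the C3' proton, so C3' is not touched.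

Step 10
Reactants: 16 [(2S,3R)-6-bromo-4-methoxy-2-ArC-2,3-dihydro-1-benzofuran-3-yl]methanol
Product: 17 (2S,3R)-6-bromo-3-[(tert-butyldimethylsilyloxy)methyl]-4-methoxy-2-ArC-2,3-dihydro-1-benzofuran
Conditions: tBuMe2SiCl, imidazole, CH2Cl2, rt
Reagents that add atoms: tert-butylchlorodimethylsilane, CC(C)(C)[Si](C)(C)Cl
Why: Silylation of the only free hydroxyl group; it protects C9'–OH against O-alkylation in step 16.

Step 11
Reactants: 17 (2S,3R)-6-bromo-3-[(tert-butyldimethylsilyloxy)methyl]-4-methoxy-2-ArC-2,3-dihydro-1-benzofuran; 18 (E)-3-(4,4,5,5-tetramethyl-1,3,2-dioxaborolan-2-yl)prop-2-en-1-ol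
Product: 19 (E)-3-(DHB)prop-2-en-1-ol
Conditions: PdCl2(dppf) (5 mol%), K3PO4, THF/H2O, 60 °C
Reagents that add atoms: none
Why: Suzuki–Miyaura coupling of the aryl bromide with an E-alkenylboronate; the alkene geometry is retained in transmetalation and reductive elimination, and the phosphate base should spare the aryl silyl ether.

Step 12
Reactants: 19 (E)-3-(DHB)prop-2-en-1-ol
Product: 20 (E)-1-bromo-3-(DHB)prop-2-ene
Conditions: CBr4, PPh3, CH2Cl2, 0 °C
Reagents that add atoms: tetrabromomethane, BrC(Br)(Br)Br
Why: Appel bromination of a primary allylic alcohol under neutral conditions; the ring B oxygens are meta to the side chain, so the bromide is not unusually labile, and it is used without storage.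

Step 13
Reactants: 21 isovanillin (3-hydroxy-4-methoxybenzaldehyde)
Product: 22 4-methoxy-3-(triisopropylsilyloxy)benzaldehyde
Conditions: iPr3SiCl, imidazole, DMF, rt
Reagents that add atoms: chlorotriisopropylsilane, CC(C)[Si](Cl)(C(C)C)C(C)C
Why: Silylation of a phenol, as in step 6.

Step 14
Reactants: 22 4-methoxy-3-(triisopropylsilyloxy)benzaldehyde; 23 ethynyltrimethylsilane
Product: 24 (S)-1-ArA-3-(trimethylsilyl)prop-2-yn-1-ol
Conditions: ZnMe2, (R,R)-ProPhenol (20 mol%), Ph3PO (40 mol%), toluene, 0 °C → rt
Reagents that add atoms: none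
Why: Zinc–ProPhenol-catalysed asymmetric alkynylation of the aldehyde; C2 is set by delivery of the alkynyl group to the Re face, which reads as (S) here because the silylalkynyl group outranks the aryl group, and the ligand antipode is the one chosen for this face.

Step 15
Reactants: 24 (S)-1-ArA-3-(trimethylsilyl)prop-2-yn-1-ol
Product: 25 (R)-1-ArA-prop-2-yn-1-ol
Conditions: AgNO3 (10 mol%), acetone/H2O, rt
Reagents that add atoms: none
Why: Silver-catalysed protodesilylation of the alkynylsilane under neutral conditions, which leaves the base-sensitive aryl silyl ether alone; the descriptor changes to (R) only because ethynyl ranks below aryl.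

Step 16
Reactants: 25 (R)-1-ArA-prop-2-yn-1-ol; 20 (E)-1-bromo-3-(DHB)prop-2-ene
Product: 26 (R)-1-ArA-prop-2-yn-1-yl (E)-3-(DHB)prop-2-en-1-yl ether
Conditions: NaH (1.05 equiv), THF, 0 °C; then 20, Bu4NI (10 mol%), THF/DMF, 0 °C → rt
Reagents that add atoms: none
Why: Williamson ether synthesis: the sodium alkoxide displaces the primary allylic bromide (SN2), so neither the carbinol centre nor the E-alkene is touched; one equivalent of base at 0 °C avoids deprotonation of the alkyne or of C2–H.

Step 17
Reactants: 26 (R)-1-ArA-prop-2-yn-1-yl (E)-3-(DHB)prop-2-en-1-yl ether; 27 pinacolborane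
Product: 28 (R,E)-1-ArA-3-Bpin-prop-2-en-1-yl (E)-3-(DHB)prop-2-en-1-yl ether
Conditions: Cp2Zr(H)Cl (10 mol%), Et3N (10 mol%), toluene, 60 °C
Reagents that add atoms: none
Why: Zirconium-hydride-catalysed hydroboration of the terminal alkyne: syn, anti-Markovnikov addition gives the E-alkenylboronate, and the 1,2-disubstituted styrene is much slower to hydrometalate.

Step 18
Reactants: 28 (R,E)-1-ArA-3-Bpin-prop-2-en-1-yl (E)-3-(DHB)prop-2-en-1-yl ether
Product: 29 (1R,2R,5S,6R,7R)-2-ArA-6-(DHB)-7-Bpin-3-oxabicyclo[3.2.0]heptane
Conditions: thioxanthone (10 mol%), CH2Cl2 (0.02 M), 405 nm LEDs, rt, argon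
Reagents that add atoms: none
Why: Thioxanthone (triplet energy near 65 kcal/mol) passes its triplet energy to the only low-lying chromophore, the ring B styrene (near 60 kcal/mol); the alkenylboronate and the silylated arenes lie well above it. The styrene triplet behaves as a 1,2-diradical whose β-carbon C4 adds to C3 in a 5-exo-trig closure that forms the tetrahydrofuran and leaves a benzylic radical at C7 and a boron-stabilised radical at C9; after intersystem crossing these two centres couple, closing the cyclobutane by 1,4-diradical recombination (C7–C9). The closest known reaction type is the sensitised intramolecular styrene–alkenylboronate [2+2] cycloaddition of 1,6-dienes, which gives the straight and not the crossed adduct (rule of five). C3 is set in the first bond formation: in the chair-like 5-exo transition state ring A on C2 lies pseudo-equatorial, so C9 ends trans to ring A (the Beckwith–Houk preference of a 4-substituted hexenyl radical) and ring A sits on the convex face of the bicycle. C4 is then fixed by ring strain, since only the cis-fused 3-oxabicyclo[3.2.0]heptane can close; a diradical with the trans arrangement reverts to the diene and is recycled, which also makes E/Z isomerisation of the styrene harmless. C7 and C9 are set at the recombination without reliable control (29 is drawn with aryl exo and boron endo), and both are erased later. The step thus needs chemoselective excitation and facial selectivity with respect to C2; the triplet-energy gap should secure the first and the C2 stereocentre the second, while hydrogen abstraction by the sensitiser from the doubly activated C2–H is the side reaction to suppress by working dilute and with a low sensitiser loading.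

Step 19
Reactants: 29 (1R,2R,5S,6R,7R)-2-ArA-6-(DHB)-7-Bpin-3-oxabicyclo[3.2.0]heptane
Product: 30 (1S,2R,5S,6R,7R)-2-ArA-6-(DHB)-3-oxabicyclo[3.2.0]heptan-7-ol
Conditions: NaBO3·4H2O, THF/H2O, rt
Reagents that add atoms: sodium perborate tetrahydrate (NaBO3·4H2O), [Na+].[Na+].O[B-]1(O)OO[B-](O)(O)OO1
Why: Oxidation of the secondary alkylboronate by 1,2-migration from boron to oxygen with retention; the mildly basic medium should spare the aryl silyl ethers, and the C9 configuration is irrelevant to what follows.

Step 20
Reactants: 30 (1S,2R,5S,6R,7R)-2-ArA-6-(DHB)-3-oxabicyclo[3.2.0]heptan-7-ol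
Product: 32 [(2R,3S,4S)-2-ArA-4-(DHB-methyl)tetrahydrofuran-3-yl]methanol, via tetrahydrofuran-3-carbaldehyde 31 (not isolated)
Conditions: [Ir(dF(CF3)ppy)2(5,5'-d(CF3)bpy)]PF6 (2 mol%), 2,4,6-(iPr)3C6H2SH (25 mol%), 2,4,6-collidine, CH2Cl2, blue LEDs, rt; then MeOH, NaBH4, 0 °C
Reagents that add atoms: none
Why: Photocatalytic proton-coupled electron transfer generates the C9 alkoxy radical (radical ring opening of a cyclobutanol); its β-scission is driven by ring strain and goes towards the benzylic C7 radical and not the secondary C3 radical, and the thiol gives C7 its hydrogen. NaBH4 then reduces aldehyde 31 in the same flask before C3 can epimerise, so C3 and C4 keep the cis arrangement inherited from the ring fusion.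

Step 21
Reactants: 32 [(2R,3S,4S)-2-ArA-4-(DHB-methyl)tetrahydrofuran-3-yl]methanol
Product: 33 [(2R,3S,4S)-2-(3-hydroxy-4-methoxyphenyl)-4-{[(2S,3R)-2-(4-hydroxy-3-methoxyphenyl)-3-(hydroxymethyl)-4-methoxy-2,3-dihydro-1-benzofuran-6-yl]methyl}tetrahydrofuran-3-yl]methanol (CNP0242386.1)
Conditions: Bu4NF, AcOH, THF, 0 °C → rt
Reagents that add atoms: none
Why: Fluoride cleaves the two aryl and the one alkyl silyl ether in one operation; acetic acid buffering should keep the ring C phenoxide from opening the dihydrobenzofuran through a quinone methide, and no stereocentre is touched.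

## Compound list

1 | 4-bromo-2,6-dimethoxybenzaldehyde | COc1cc(Br)cc(OC)c1C=O | starting material
2 | 4-bromo-2-hydroxy-6-methoxybenzaldehyde | COc1cc(Br)cc(O)c1C=O | intermediate
3 | 4-bromo-2-methoxy-6-(methoxymethoxy)benzaldehyde | COCOc1cc(Br)cc(OC)c1C=O | intermediate
4 | p-toluenesulfonylmethyl isocyanide | [C-]#[N+]CS(=O)(=O)c1ccc(C)cc1 | starting material
5 | N-[2-ArB-1-(p-toluenesulfonyl)ethenyl]formamide | O=CNC(=Cc1c(OC)cc(Br)cc1OCOC)S(=O)(=O)c1ccc(C)cc1 | intermediate (not isolated)
6 | 2-[4-bromo-2-methoxy-6-(methoxymethoxy)phenyl]acetonitrile | COCOc1cc(Br)cc(OC)c1CC#N | intermediate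
7 | 2-[4-bromo-2-methoxy-6-(methoxymethoxy)phenyl]acetic acid | COCOc1cc(Br)cc(OC)c1CC(=O)O | intermediate
8 | (S)-4-benzyl-1,3-oxazolidin-2-one | O=C1N[C@@H](Cc2ccccc2)CO1 | starting material
9 | mixed anhydride of 7 and pivalic acid | COCOc1cc(Br)cc(OC)c1CC(=O)OC(=O)C(C)(C)C | intermediate (not isolated)
10 | (S)-4-benzyl-3-(2-ArB-acetyl)-1,3-oxazolidin-2-one | COCOc1cc(Br)cc(OC)c1CC(=O)N1C(=O)OC[C@@H]1Cc1ccccc1 | intermediate
11 | vanillin | COc1cc(C=O)ccc1O | starting material
12 | 3-methoxy-4-(triisopropylsilyloxy)benzaldehyde | COc1cc(C=O)ccc1O[Si](C(C)C)(C(C)C)C(C)C | intermediate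
13 | (S)-4-benzyl-3-[(2S,3S)-2-ArB-3-hydroxy-3-ArC-propanoyl]-1,3-oxazolidin-2-one | COCOc1cc(Br)cc(OC)c1[C@@H]([C@H](O)c1ccc(O[Si](C(C)C)(C(C)C)C(C)C)c(OC)c1)C(=O)N1C(=O)OC[C@@H]1Cc1ccccc1 | intermediate
14 | (1S,2R)-2-ArB-1-ArC-propane-1,3-diol | COCOc1cc(Br)cc(OC)c1[C@@H]([C@H](O)c1ccc(O[Si](C(C)C)(C(C)C)C(C)C)c(OC)c1)CO | intermediate
15 | (1S,2R)-2-(4-bromo-2-hydroxy-6-methoxyphenyl)-1-ArC-propane-1,3-diol | COc1cc(Br)cc(O)c1[C@@H]([C@H](O)c1ccc(O[Si](C(C)C)(C(C)C)C(C)C)c(OC)c1)CO | intermediate (not isolated)
16 | [(2S,3R)-6-bromo-4-methoxy-2-ArC-2,3-dihydro-1-benzofuran-3-yl]methanol | Brc1cc(OC)c2c(c1)O[C@H](c1ccc(O[Si](C(C)C)(C(C)C)C(C)C)c(OC)c1)[C@H]2CO | intermediate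
17 | (2S,3R)-6-bromo-3-[(tert-butyldimethylsilyloxy)methyl]-4-methoxy-2-ArC-2,3-dihydro-1-benzofuran | Brc1cc(OC)c2c(c1)O[C@H](c1ccc(O[Si](C(C)C)(C(C)C)C(C)C)c(OC)c1)[C@H]2CO[Si](C)(C)C(C)(C)C | intermediate
18 | (E)-3-(4,4,5,5-tetramethyl-1,3,2-dioxaborolan-2-yl)prop-2-en-1-ol | OC/C=C/B1OC(C)(C)C(C)(C)O1 | starting material
19 | (E)-3-(DHB)prop-2-en-1-ol | OC/C=C/c1cc(OC)c2c(c1)O[C@H](c1ccc(O[Si](C(C)C)(C(C)C)C(C)C)c(OC)c1)[C@H]2CO[Si](C)(C)C(C)(C)C | intermediate
20 | (E)-1-bromo-3-(DHB)prop-2-ene | BrC/C=C/c1cc(OC)c2c(c1)O[C@H](c1ccc(O[Si](C(C)C)(C(C)C)C(C)C)c(OC)c1)[C@H]2CO[Si](C)(C)C(C)(C)C | intermediate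
21 | isovanillin | COc1ccc(C=O)cc1O | starting material
22 | 4-methoxy-3-(triisopropylsilyloxy)benzaldehyde | COc1ccc(C=O)cc1O[Si](C(C)C)(C(C)C)C(C)C | intermediate
23 | ethynyltrimethylsilane | C#C[Si](C)(C)C | starting material
24 | (S)-1-ArA-3-(trimethylsilyl)prop-2-yn-1-ol | COc1ccc([C@H](O)C#C[Si](C)(C)C)cc1O[Si](C(C)C)(C(C)C)C(C)C | intermediate
25 | (R)-1-ArA-prop-2-yn-1-ol | COc1ccc([C@H](O)C#C)cc1O[Si](C(C)C)(C(C)C)C(C)C | intermediate
26 | (R)-1-ArA-prop-2-yn-1-yl (E)-3-(DHB)prop-2-en-1-yl ether | COc1ccc([C@H](OC/C=C/c2cc(OC)c3c(c2)O[C@H](c2ccc(O[Si](C(C)C)(C(C)C)C(C)C)c(OC)c2)[C@H]3CO[Si](C)(C)C(C)(C)C)C#C)cc1O[Si](C(C)C)(C(C)C)C(C)C | intermediate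
27 | pinacolborane | CC1(C)OBOC1(C)C | starting material
28 | (R,E)-1-ArA-3-Bpin-prop-2-en-1-yl (E)-3-(DHB)prop-2-en-1-yl ether | COc1ccc([C@H](OC/C=C/c2cc(OC)c3c(c2)O[C@H](c2ccc(O[Si](C(C)C)(C(C)C)C(C)C)c(OC)c2)[C@H]3CO[Si](C)(C)C(C)(C)C)/C=C/B2OC(C)(C)C(C)(C)O2)cc1O[Si](C(C)C)(C(C)C)C(C)C | intermediate
29 | (1R,2R,5S,6R,7R)-2-ArA-6-(DHB)-7-Bpin-3-oxabicyclo[3.2.0]heptane (cis-fused, ring A exo; one C6/C7 epimer) | COc1ccc([C@@H]2OC[C@H]3[C@H](c4cc(OC)c5c(c4)O[C@H](c4ccc(O[Si](C(C)C)(C(C)C)C(C)C)c(OC)c4)[C@H]5CO[Si](C)(C)C(C)(C)C)[C@@H](B4OC(C)(C)C(C)(C)O4)[C@@H]23)cc1O[Si](C(C)C)(C(C)C)C(C)C | intermediate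
30 | (1S,2R,5S,6R,7R)-2-ArA-6-(DHB)-3-oxabicyclo[3.2.0]heptan-7-ol | COc1ccc([C@@H]2OC[C@H]3[C@H](c4cc(OC)c5c(c4)O[C@H](c4ccc(O[Si](C(C)C)(C(C)C)C(C)C)c(OC)c4)[C@H]5CO[Si](C)(C)C(C)(C)C)[C@@H](O)[C@@H]23)cc1O[Si](C(C)C)(C(C)C)C(C)C | intermediate
31 | (2R,3R,4S)-2-ArA-4-(DHB-methyl)tetrahydrofuran-3-carbaldehyde | COc1ccc([C@@H]2OC[C@@H](Cc3cc(OC)c4c(c3)O[C@H](c3ccc(O[Si](C(C)C)(C(C)C)C(C)C)c(OC)c3)[C@H]4CO[Si](C)(C)C(C)(C)C)[C@H]2C=O)cc1O[Si](C(C)C)(C(C)C)C(C)C | intermediate (not isolated)
32 | [(2R,3S,4S)-2-ArA-4-(DHB-methyl)tetrahydrofuran-3-yl]methanol | COc1ccc([C@@H]2OC[C@@H](Cc3cc(OC)c4c(c3)O[C@H](c3ccc(O[Si](C(C)C)(C(C)C)C(C)C)c(OC)c3)[C@H]4CO[Si](C)(C)C(C)(C)C)[C@H]2CO)cc1O[Si](C(C)C)(C(C)C)C(C)C | intermediate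
33 | CNP0242386.1, (2R,3S,4S,2'S,3'R) | COc1ccc([C@@H]2OC[C@@H](Cc3cc(OC)c4c(c3)O[C@H](c3ccc(O)c(OC)c3)[C@H]4CO)[C@H]2CO)cc1O | target

## Step count and least certain steps

Total: 21 steps. Longest linear sequence: 17 steps (steps 1–5, 7–12 and 16–21); steps 6 and 13–15 are side branches.

Step 18 (key step). What may go wrong: poor facial selectivity in the first C3–C4 bond formation (the C2/C3 cis series), hydrogen abstraction by the sensitiser triplet at C2–H with loss of the C2 configuration, or E/Z isomerisation outpacing closure. The fallback forms the same C3–C4 bond by a ground-state radical cyclisation; it sets out from 25 and 20 and comes back at 32. Partial hydrogenation of 25 (H2, Pd/CaCO3 poisoned with Pb(OAc)2, quinoline) would give (R)-1-ArA-prop-2-en-1-ol F1. Hydroxyl-directed epoxidation (VO(acac)2, tBuOOH) would give (S)-ArA-(oxiran-2-yl)methanol F2 as a mixture at the oxirane carbon, which is of no consequence because that carbon becomes a radical. O-Alkylation with 20 (NaH, THF, 0 °C) would give the epoxy cinnamyl ether F3. Cp2TiCl (from Cp2TiCl2 and Zn, THF) would open the oxirane by electron transfer from trivalent titanium to the C3 radical with the titanium alkoxide on C9; 5-exo cyclisation onto the styrene with the same chair-like 2,3-trans/3,4-cis preference, reduction of the benzylic radical and protonation then give 32 (Nugent–RajanBabu reductive epoxide cyclisation).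

Step 20. What may go wrong: oxidation of the electron-rich arenes by the excited photocatalyst, leading to benzylic C–H or C–C cleavage elsewhere, and epimerisation at C3 if the aldehyde lingers before reduction. The fallback generates the same alkoxy radical reductively; it sets out from 30 and comes back at 31 and then 32. Mitsunobu reaction of 30 with N-hydroxyphthalimide (PPh3, iPrO2CN=NCO2iPr, THF) would give the N-cyclobutoxyphthalimide F4 (inversion at C9, irrelevant). Visible-light reduction with Hantzsch ester and fac-Ir(ppy)3 cleaves the N–O bond, β-scission gives the C7 radical, which takes hydrogen from the dihydropyridine, and 31 is reduced with NaBH4 as before.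

Step 14. What may go wrong: insufficient enantioselectivity or slow addition with the electron-rich aldehyde, or the wrong facial sense for the chosen ligand antipode. The fallback replaces catalytic induction by enzymatic resolution; it sets out from 22 and comes back at 25. Addition of HC≡CMgBr (THF, 0 °C) would give racemic 1-ArA-prop-2-yn-1-ol F5. Pseudomonas cepacia lipase with vinyl acetate should acylate the (R)-enantiomer (Kazlauskas rule, aryl as the large group) to (R)-1-ArA-prop-2-yn-1-yl acetate F6 and leave (S)-1-ArA-prop-2-yn-1-ol F7 behind. iBu2AlH (CH2Cl2, −78 °C) removes the acetyl group from F6 and gives 25.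

Step 3. What may go wrong: incomplete fragmentation of the isocyanide adduct with a di-ortho-substituted, electron-rich aldehyde, so that the reductive cyanation stalls. The fallback is a different one-carbon homologation; it sets out from 3 and comes back at 7, which also removes step 4. Addition of trichloromethanide (CHCl3, KOH, DMF, 0 °C) would give 2,2,2-trichloro-1-ArB-ethanol F8. NaBH4 and NaOH in tBuOH convert it through the gem-dichloroepoxide into the arylacetic acid 7 (Jocic-type reductive homologation).

Step 16. What may go wrong: silyl transfer from an aryl silyl ether to the sodium alkoxide, or base-induced propargyl–allenyl isomerisation and [2,3]-Wittig rearrangement of the product. The fallback forms the ether without a free alkali alkoxide; it sets out from 19 and 25 and comes back at 26. 19 would be converted into (E)-3-(DHB)prop-2-en-1-yl methyl carbonate F9 (ClCO2Me, pyridine). Zerovalent palladium (Pd(PPh3)4) ionises F9 to the π-allyl complex, which the zinc alkoxide of 25 (ZnEt2, 0.5 equiv) attacks at the unsubstituted terminus (Tsuji–Trost allylic etherification), giving the linear E ether 26.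

## Further compounds

F1 | step 18 | (R)-1-ArA-prop-2-en-1-ol | COc1ccc([C@H](O)C=C)cc1O[Si](C(C)C)(C(C)C)C(C)C
F2 | step 18 | (S)-ArA-(oxiran-2-yl)methanol, mixture at the oxirane carbon | COc1ccc([C@H](O)C2CO2)cc1O[Si](C(C)C)(C(C)C)C(C)C
F3 | step 18 | (E)-3-(DHB)prop-2-en-1-yl ether of F2 | COc1ccc([C@H](OC/C=C/c2cc(OC)c3c(c2)O[C@H](c2ccc(O[Si](C(C)C)(C(C)C)C(C)C)c(OC)c2)[C@H]3CO[Si](C)(C)C(C)(C)C)C2CO2)cc1O[Si](C(C)C)(C(C)C)C(C)C
F4 | step 20 | N-cyclobutoxyphthalimide from 30, C7 epimer of the bicycle | COc1ccc([C@@H]2OC[C@H]3[C@H](c4cc(OC)c5c(c4)O[C@H](c4ccc(O[Si](C(C)C)(C(C)C)C(C)C)c(OC)c4)[C@H]5CO[Si](C)(C)C(C)(C)C)[C@H](ON4C(=O)c5ccccc5C4=O)[C@@H]23)cc1O[Si](C(C)C)(C(C)C)C(C)C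
F5 | step 14 | racemic 1-ArA-prop-2-yn-1-ol | COc1ccc(C(O)C#C)cc1O[Si](C(C)C)(C(C)C)C(C)C
F6 | step 14 | (R)-1-ArA-prop-2-yn-1-yl acetate | COc1ccc([C@H](OC(C)=O)C#C)cc1O[Si](C(C)C)(C(C)C)C(C)C
F7 | step 14 | (S)-1-ArA-prop-2-yn-1-ol | COc1ccc([C@@H](O)C#C)cc1O[Si](C(C)C)(C(C)C)C(C)C
F8 | step 3 | 2,2,2-trichloro-1-ArB-ethanol, racemic | COCOc1cc(Br)cc(OC)c1C(O)C(Cl)(Cl)Cl
F9 | step 16 | (E)-3-(DHB)prop-2-en-1-yl methyl carbonate | COC(=O)OC/C=C/c1cc(OC)c2c(c1)O[C@H](c1ccc(O[Si](C(C)C)(C(C)C)C(C)C)c(OC)c1)[C@H]2CO[Si](C)(C)C(C)(C)C
A1 | alternative 1 | (S)-7-chloro-5-methoxy-2-(3-methoxy-4-tosyloxyphenyl)chroman-4-one | O=C1C[C@@H](c2ccc(OS(=O)(=O)c3ccc(C)cc3)c(OC)c2)Oc2cc(Cl)cc(OC)c12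
A2 | alternative 1 | methyl (2S,3S)-6-chloro-4-methoxy-2-(3-methoxy-4-tosyloxyphenyl)-2,3-dihydro-1-benzofuran-3-carboxylate | Clc1cc(OC)c2c(c1)O[C@H](c1ccc(OS(=O)(=O)c3ccc(C)cc3)c(OC)c1)[C@H]2C(=O)OC
A3 | alternative 2 | 3-{[(3S,4S,5R)-4-(benzyloxymethyl)-5-(3-benzyloxy-4-methoxyphenyl)tetrahydrofuran-3-yl]methyl}cyclobut-2-en-1-one | COc1ccc([C@@H]2OC[C@@H](CC3=CC(=O)C3)[C@H]2COCc2ccccc2)cc1OCc1ccccc1
A4 | alternative 2 | triisopropylsilyl ynol ether of (3R,4R)-4-(4-benzyloxy-3-methoxyphenyl)-3-(benzyloxymethyl)-4-(tert-butyldimethylsilyloxy)but-1-yn-1-ol | CC(C)[Si](OC#C[C@H](COCc1ccccc1)[C@@H](O[Si](C)(C)C(C)(C)C)c1ccc(OCc2ccccc2)c(OC)c1)(C(C)C)C(C)C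
A5 | alternative 2 | 2,5-disubstituted resorcinol mono-triisopropylsilyl ether (ring B with both side chains) | COc1ccc([C@@H]2OC[C@@H](Cc3cc(O[Si](C(C)C)(C(C)C)C(C)C)c([C@H](COCc4ccccc4)[C@@H](O[Si](C)(C)C(C)(C)C)c4ccc(OCc5ccccc5)c(OC)c4)c(O)c3)[C@H]2COCc2ccccc2)cc1OCc1ccccc1
A6 | alternative 3 | 3-methoxy-2-(trimethylsilyl)phenyl triflate carrying the tetrahydrofuran half at C5 | COc1ccc([C@@H]2OC[C@@H](Cc3cc(OC)c([Si](C)(C)C)c(OS(=O)(=O)C(F)(F)F)c3)[C@H]2COCc2ccccc2)cc1OCc1ccccc1
A7 | alternative 3 | (R)-(4-benzyloxy-3-methoxyphenyl)[(S)-oxiran-2-yl]methanol (erythro) | O[C@H](c1ccc(OCc2ccccc2)c(OC)c1)[C@@H]1CO1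
A8 | alternative 3 | tri-O-benzyl 33 with free C9' hydroxyl | COc1ccc([C@@H]2OC[C@@H](Cc3cc(OC)c4c(c3)O[C@H](c3ccc(OCc5ccccc5)c(OC)c3)[C@H]4CO)[C@H]2COCc2ccccc2)cc1OCc1ccccc1
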